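Ring C is opened at C3–C4 and at O1–C8a. This reveals O1–C2–C3 as a ring-opened aryl epoxide and C4–C4a–C8a as an ortho-fluoroaryl acyl anion. In the key step the lithiated 1,3-dithiane on ring A attacks the CH2 end of (R)-4-(methoxymethoxy)styrene oxide. The alkoxide released by the strain of the epoxide then displaces fluoride at C8a in the same flask, closing ring C as its C4 dithioketal. The step exploits the 1,3-relationship of O1 and C3 across stereocentre C2, whose C2–O1 bond is never broken, and the meta position of the C5 and C7 oxygens to C8a. The precursors are an aryl dithiane and an enantiopure epoxide; the C6 prenyl group follows by ortho-metalation.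

Key step: step 6

Remark: the descriptor in the target corresponds to (2S). Flavanone numbering (O1, C2, C3, C4, C4a, C5 to C8, C8a; ring A = benzo ring, ring B = 2-aryl group, ring C = pyranone ring) is used for all intermediates.

Step 1
Reactants: 1 5-fluorobenzene-1,3-diol (5-fluororesorcinol)
Product: 2 1-fluoro-3,5-bis(methoxymethoxy)benzene
Conditions: MOMCl, i-Pr2NEt, CH2Cl2, 0 °C to rt
Reagents that add atoms: chloromethyl methyl ether (MOMCl), COCCl
Why: Standard acetal protection (O-alkylation of the phenols by MOMCl under amine base) gives base-stable ethers that later steer the ortho-metalations and are all removed together in the last step.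

Step 2
Reactants: 2 1-fluoro-3,5-bis(methoxymethoxy)benzene
Product: 4 1-fluoro-3,5-bis(methoxymethoxy)-2-methylbenzene, via aryllithium 3 (not isolated)
Conditions: n-BuLi, THF, −78 °C; MeI, −78 °C to rt
Reagents that add atoms: iodomethane, CI
Why: Directed ortho-metalation: at −78 °C n-BuLi removes only a C–H that is acidified by the adjacent fluorine and reached from a MOM oxygen (the two such sites are equivalent, whereas the C–H between the two MOM ethers needs about 0 °C), and the cold SN2 quench with MeI outruns loss of LiF to an aryne.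

Step 3
Reactants: 4 1-fluoro-3,5-bis(methoxymethoxy)-2-methylbenzene; 5 1,3-dithiane
Product: 9 2-[2-fluoro-4,6-bis(methoxymethoxy)-3-methylphenyl]-1,3-dithiane, via aryllithium 6 (not isolated), via arylmagnesium bromide 7 (not isolated), via 2-chloro-1,3-dithiane 8 (not isolated)
Conditions: flask A: 4, n-BuLi, THF, −78 °C, then MgBr2·OEt2, −78 to −20 °C; flask B: 5, NCS, benzene, rt, filtered; B into A, −20 °C to rt
Reagents that add atoms: none
Why: A second directed ortho-metalation takes the last C–H next to fluorine, transmetalation gives a Grignard reagent that resists elimination to an aryne, and its known substitution on the α-chloro sulfide 8 (which reacts through the sulfur-stabilised dithianyl cation) installs C4 as a masked acyl anion without any acid that would strip the MOM groups.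

Step 4
Reactants: 10 2-chloro-1-(4-hydroxyphenyl)ethan-1-one
Product: 11 2-chloro-1-[4-(methoxymethoxy)phenyl]ethan-1-one
Conditions: MOMCl, i-Pr2NEt, CH2Cl2, 0 °C to rt
Reagents that add atoms: chloromethyl methyl ether (MOMCl), COCCl
Why: MOM protection under a hindered amine base, in which the very reactive MOMCl captures the phenol faster than the α-chloro ketone can be displaced.

Step 5
Reactants: 11 2-chloro-1-[4-(methoxymethoxy)phenyl]ethan-1-one
Product: 13 (2R)-2-[4-(methoxymethoxy)phenyl]oxirane, via (R)-chlorohydrin 12 (not isolated)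
Conditions: Cp*RhCl[(S,S)-TsDPEN] (0.2 mol %), HCO2H/Et3N (5:2), EtOAc, rt; then 2 M aq. NaOH, i-PrOH, 0 °C to rt
Reagents that add atoms: none
Why: Noyori–Ikariya asymmetric transfer hydrogenation sets the stereocentre, the (S,S)-TsDPEN ligand delivering hydride to the ketone face that gives the (R)-chlorohydrin (the same spatial sense as (S)-1-arylethanols from acetophenones), and the intramolecular Williamson closure takes place at the CH2Cl carbon so that the configuration is kept.

Step 6
Reactants: 9 2-[2-fluoro-4,6-bis(methoxymethoxy)-3-methylphenyl]-1,3-dithiane; 13 (2R)-2-[4-(methoxymethoxy)phenyl]oxirane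
Product: 16 (2S)-5,7-bis(methoxymethoxy)-2-[4-(methoxymethoxy)phenyl]-8-methylspiro[chromane-4,2'-[1,3]dithiane], via lithiated dithiane 14 (not isolated), via lithium alkoxide 15 (not isolated)
Conditions: n-BuLi, THF, −78 to −30 °C; 13, DMPU, −30 °C to rt; then 65 °C
Reagents that add atoms: none
Why: n-BuLi removes the dithiane C–H of 9 (below −30 °C, where the C6–H between the MOM ethers is still inert) to give the acyl anion equivalent 14, which opens epoxide 13 by SN2 attack at the unsubstituted CH2 carbon (C3–C4 bond); the lithium alkoxide 15 set free by this strain release then adds to C8a on warming and expels fluoride by addition–elimination (O1–C8a bond), with precipitation of LiF making the closure irreversible. The closest known reaction types are the Corey–Seebach alkylation of lithiated dithianes by terminal epoxides and the intramolecular SNAr etherification of aryl fluorides by alkoxides, run here as one anionic [3+3] annulation. Ring C closes in a six-membered mode by ipso attack of O1 on the sp2 carbon C8a (6-exo-trig with respect to the C8–C8a bond), and the quaternary dithioketal carbon C4 presses the alkoxide against the C–F bond (Thorpe–Ingold effect). No new stereocentre is made: C2 comes from 13 with its C–O bond intact, so the (R)-epoxide appears as (2S)-16 only because CH2 and aryl change places in the CIP ranking. The step needs opening at CH2 and not at the benzylic carbon, which the bulk of the tertiary carbanion and the Li+-binding DMPU (no Lewis-acid opening or Meinwald rearrangement of the electron-rich epoxide) secure, and closure at C8a and not at C5, which the far better leaving group fluoride secures and which fixes the methyl group at C8. The C5 and C7 oxygens are meta to C8a and therefore do not feed electrons into the anionic σ-complex, no C–H next to fluorine is left for aryne formation, and the dithioketal shuts off the retro-aldol and E1cB paths that would racemise C2 at the ketone level.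

Step 7
Reactants: 16 (2S)-5,7-bis(methoxymethoxy)-2-[4-(methoxymethoxy)phenyl]-8-methylspiro[chromane-4,2'-[1,3]dithiane]
Product: 18 (2S)-5,7-bis(methoxymethoxy)-2-[4-(methoxymethoxy)phenyl]-8-methyl-6-(3-methylbut-2-en-1-yl)spiro[chromane-4,2'-[1,3]dithiane], via C6-aryllithium 17 (not isolated)
Conditions: n-BuLi, THF, −20 to 0 °C; CuBr·SMe2 (10 mol %), prenyl bromide, −20 °C to rt
Reagents that add atoms: prenyl bromide (1-bromo-3-methylbut-2-ene), CC(C)=CCBr
Why: Directed ortho-metalation at C6, the only ring A C–H and the only site in 16 flanked by two MOM ethers, followed by CuBr·SMe2-catalysed SN2 allylation gives the linear prenyl group, while the dithioketal shields C4 from the organolithium.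

Step 8
Reactants: 18 (2S)-5,7-bis(methoxymethoxy)-2-[4-(methoxymethoxy)phenyl]-8-methyl-6-(3-methylbut-2-en-1-yl)spiro[chromane-4,2'-[1,3]dithiane]
Product: 19 (2S)-5,7-bis(methoxymethoxy)-2-[4-(methoxymethoxy)phenyl]-8-methyl-6-(3-methylbut-2-en-1-yl)chroman-4-one
Conditions: MeI, CaCO3, MeCN/H2O (9:1), 45 °C
Reagents that add atoms: water, O
Why: Alkylative dithioketal hydrolysis: S-methylation makes sulfur a leaving group, the thionium ion is stabilised by the electron-rich ring A and trapped by water, and the CaCO3 buffer keeps the medium neutral so that the prenyl alkene, the MOM ethers and the base-sensitive C2 centre of the flavanone are untouched.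

Step 9
Reactants: 19 (2S)-5,7-bis(methoxymethoxy)-2-[4-(methoxymethoxy)phenyl]-8-methyl-6-(3-methylbut-2-en-1-yl)chroman-4-one
Product: 20 (2S)-5,7,4'-trihydroxy-8-methyl-6-prenylflavanone
Conditions: 3 M aq. HCl, MeOH, rt to 40 °C
Reagents that add atoms: none
Why: Acid-catalysed transacetalisation of the three MOM ethers to methanol, a mild deprotection in common use for prenylated flavanones, avoids the basic media that racemise C2 by retro-oxa-Michael opening and stays below the acidity and temperature at which the C6 prenyl group cyclises onto the C5 or C7 phenol.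

Compound list
1 | 5-fluorobenzene-1,3-diol (5-fluororesorcinol) | Oc1cc(O)cc(F)c1 | starting material
2 | 1-fluoro-3,5-bis(methoxymethoxy)benzene | COCOc1cc(F)cc(OCOC)c1 | intermediate
3 | [2-fluoro-4,6-bis(methoxymethoxy)phenyl]lithium | [Li]c1c(F)cc(OCOC)cc1OCOC | intermediate
4 | 1-fluoro-3,5-bis(methoxymethoxy)-2-methylbenzene | Cc1c(F)cc(OCOC)cc1OCOC | intermediate
5 | 1,3-dithiane | C1CSCSC1 | starting material
6 | [2-fluoro-4,6-bis(methoxymethoxy)-3-methylphenyl]lithium | Cc1c(F)c([Li])c(OCOC)cc1OCOC | intermediate
7 | [2-fluoro-4,6-bis(methoxymethoxy)-3-methylphenyl]magnesium bromide | Cc1c(F)c([Mg]Br)c(OCOC)cc1OCOC | intermediate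
8 | 2-chloro-1,3-dithiane | ClC1SCCCS1 | intermediate
9 | 2-[2-fluoro-4,6-bis(methoxymethoxy)-3-methylphenyl]-1,3-dithiane | Cc1c(F)c(C2SCCCS2)c(OCOC)cc1OCOC | intermediate
10 | 2-chloro-1-(4-hydroxyphenyl)ethan-1-one | O=C(CCl)c1ccc(O)cc1 | starting material
11 | 2-chloro-1-[4-(methoxymethoxy)phenyl]ethan-1-one | COCOc1ccc(cc1)C(=O)CCl | intermediate
12 | (1R)-2-chloro-1-[4-(methoxymethoxy)phenyl]ethan-1-ol | ClC[C@@H](c1ccc(OCOC)cc1)O | intermediate
13 | (2R)-2-[4-(methoxymethoxy)phenyl]oxirane | C1[C@@H](c2ccc(OCOC)cc2)O1 | intermediate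
14 | 2-[2-fluoro-4,6-bis(methoxymethoxy)-3-methylphenyl]-2-lithio-1,3-dithiane | Cc1c(F)c(C2([Li])SCCCS2)c(OCOC)cc1OCOC | intermediate
15 | lithium (1S)-2-{2-[2-fluoro-4,6-bis(methoxymethoxy)-3-methylphenyl]-1,3-dithian-2-yl}-1-[4-(methoxymethoxy)phenyl]ethan-1-olate | Cc1c(F)c(c(OCOC)cc1OCOC)C1(SCCCS1)C[C@@H](c1ccc(OCOC)cc1)O[Li] | intermediate
16 | (2S)-5,7-bis(methoxymethoxy)-2-[4-(methoxymethoxy)phenyl]-8-methylspiro[chromane-4,2'-[1,3]dithiane] | c1c(OCOC)c(C)c2c(c1OCOC)C1(SCCCS1)C[C@@H](c1ccc(OCOC)cc1)O2 | intermediate
17 | 6-lithio derivative of 16 | [Li]c1c(OCOC)c(C)c2c(c1OCOC)C1(SCCCS1)C[C@@H](c1ccc(OCOC)cc1)O2 | intermediate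
18 | (2S)-5,7-bis(methoxymethoxy)-2-[4-(methoxymethoxy)phenyl]-8-methyl-6-(3-methylbut-2-en-1-yl)spiro[chromane-4,2'-[1,3]dithiane] | CC(C)=CCc1c(OCOC)c(C)c2c(c1OCOC)C1(SCCCS1)C[C@@H](c1ccc(OCOC)cc1)O2 | intermediate
19 | (2S)-5,7-bis(methoxymethoxy)-2-[4-(methoxymethoxy)phenyl]-8-methyl-6-(3-methylbut-2-en-1-yl)chroman-4-one | CC(C)=CCc1c(OCOC)c(C)c2c(c1OCOC)C(=O)C[C@@H](c1ccc(OCOC)cc1)O2 | intermediate
20 | (2S)-5,7,4'-trihydroxy-8-methyl-6-prenylflavanone | CC(C)=CCc1c(O)c(C)c2c(c1O)C(=O)C[C@@H](c1ccc(O)cc1)O2 | target

Total step count: 9. Longest linear sequence: 7 steps (1, 2, 3, 6, 7, 8, 9).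

Steps most likely to fail

1. Step 6.
- What may go wrong: the fluoride displacement may stall, because at the dithioketal level ring A carries no π-acceptor. Prolonged heating may then erode alkoxide 15 by fragmentation.
- Starting point: the fallback makes the two bonds one at a time and closes the ring at the ketone level. It sets out from lithium alkoxide 15, made from 9 and 13 as in step 6 but kept at rt or below.
- Silyl trap: Et3SiCl traps 15 as the triethylsilyl ether of the ring-opened alcohol F1.
- Prenylation: n-BuLi (THF, 0 °C) metalates the C–H between the two MOM ethers to the aryllithium F2, and prenyl bromide gives the prenylated silyl ether F3.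
- Unmasking: MeI and CaCO3 in aqueous MeCN free the β-silyloxy 2-fluoroaryl ketone F4.
- Ring closure: catalytic CsF in DMF then runs a fluoride-relay SNAr. The C4 carbonyl ortho to C8a activates the C–F bond, and each closure releases the fluoride that desilylates the next molecule, so no stoichiometric base meets the aldol-type ketone.
- Return: the fallback comes back to the route at 19.

2. Step 7.
- What may go wrong: metalation may lose site selectivity (ring B ortho to its MOM ether, or C2–H with erosion of configuration), or butyllithium may attack sulfur.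
- Unmasking: the fallback uses electrophilic instead of anionic prenylation and sets out from 16. MeI and CaCO3 in aqueous MeCN give (2S)-5,7-bis(methoxymethoxy)-2-[4-(methoxymethoxy)phenyl]-8-methylchroman-4-one F5.
- Deprotection: HCl in MeOH gives (2S)-5,7,4'-trihydroxy-8-methylflavanone F6.
- Prenylation: Friedel–Crafts prenylation with 2-methylbut-3-en-2-ol and BF3·OEt2 in dioxane then reaches C6, the only open position of ring A.
- Return: the fallback comes back at 20.

3. Step 3.
- What may go wrong: the Grignard reagent may be lost by proton transfer from chloride 8 or from residual succinimide, or 8 may decompose before coupling.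
- Formylation: the fallback builds the thioacetal on a carbonyl group and sets out from aryllithium 6. A DMF quench at −78 °C gives 2-fluoro-4,6-bis(methoxymethoxy)-3-methylbenzaldehyde F7.
- Thioacetalisation: neutral thioacetalisation with 1,3-bis(trimethylsilylthio)propane and catalytic ZnI2 in Et2O spares the MOM ethers.
- Return: the fallback comes back at 9.

Further compounds
F1 | step 6 | 2-[2-fluoro-4,6-bis(methoxymethoxy)-3-methylphenyl]-2-{(2S)-2-[4-(methoxymethoxy)phenyl]-2-(triethylsilyloxy)ethyl}-1,3-dithiane | Cc1c(F)c(c(OCOC)cc1OCOC)C1(SCCCS1)C[C@@H](c1ccc(OCOC)cc1)O[Si](CC)(CC)CC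
F2 | step 6 | aryllithium of F1, lithiated between the two MOM ethers | [Li]c1c(OCOC)c(C)c(F)c(c1OCOC)C1(SCCCS1)C[C@@H](c1ccc(OCOC)cc1)O[Si](CC)(CC)CC
F3 | step 6 | 2-[2-fluoro-4,6-bis(methoxymethoxy)-3-methyl-5-(3-methylbut-2-en-1-yl)phenyl]-2-{(2S)-2-[4-(methoxymethoxy)phenyl]-2-(triethylsilyloxy)ethyl}-1,3-dithiane | CC(C)=CCc1c(OCOC)c(C)c(F)c(c1OCOC)C1(SCCCS1)C[C@@H](c1ccc(OCOC)cc1)O[Si](CC)(CC)CC
F4 | step 6 | (3S)-1-[2-fluoro-4,6-bis(methoxymethoxy)-3-methyl-5-(3-methylbut-2-en-1-yl)phenyl]-3-[4-(methoxymethoxy)phenyl]-3-(triethylsilyloxy)propan-1-one | CC(C)=CCc1c(OCOC)c(C)c(F)c(c1OCOC)C(=O)C[C@@H](c1ccc(OCOC)cc1)O[Si](CC)(CC)CC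
F5 | step 7 | (2S)-5,7-bis(methoxymethoxy)-2-[4-(methoxymethoxy)phenyl]-8-methylchroman-4-one | c1c(OCOC)c(C)c2c(c1OCOC)C(=O)C[C@@H](c1ccc(OCOC)cc1)O2
F6 | step 7 | (2S)-5,7,4'-trihydroxy-8-methylflavanone | c1c(O)c(C)c2c(c1O)C(=O)C[C@@H](c1ccc(O)cc1)O2
F7 | step 3 | 2-fluoro-4,6-bis(methoxymethoxy)-3-methylbenzaldehyde | Cc1c(F)c(C=O)c(OCOC)cc1OCOC
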